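**Plan**

1. Retrosynthetic cuts: in the side chain, the C(=O)–CH= bond (alkenyl metal plus α-methylene aldehyde) and the exocyclic =CH2 (α-methylenation of a CH2CHO arm); in the ring, the epoxide C–O bond at the CH carbon (tertiary alkoxide plus trans-diaxial sulfonate), the C–CH3 bond (methyl addition to a ketone), and finally the two ring bonds CH2–CH(O) and C(=O)–CH(O-tigloyl).
2. Enabling feature: the ring holds four contiguous oxygenated carbons, CH(O)–C(CH3)(O)–C(=O)–CH(O-tigloyl). The methyl-bearing epoxide carbon with its two oxygenated neighbours is a masked 1,3-dioxan-5-one (dihydroxyacetone) unit, and the remaining CH2–CH(side chain)–CH(O) unit is an α-substituted acrolein. One amine-catalysed Michael/aldol α,α′-annulation therefore makes both ring bonds and gives a 2,4-dioxabicyclo[3.3.1]nonan-9-one.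
3. Forward order: α-allylacrolein plus 2-phenyl-1,3-dioxan-5-one → bicyclic ketol (carbocycle made, dioxane ring temporary) → tiglate → methyl carbinol → acetal removal → epoxide → CH2CHO arm → α-methylene aldehyde → alkenyl addition (side chain joined) → double oxidation.
4. Stereochemistry: absolute configuration comes from the chiral primary amine in the Michael event. The bridge fixes the two acetal C–O bonds cis, carbinol and allyl carbons settle equatorial (trans), methyl enters from the dioxane face, and backside epoxide closure puts the epoxide anti to the tiglate and syn to the side chain.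

Key step: step 2

Assumption: the quinine-derived primary amine is taken to select the α-carbon of the dioxanone that leads to the (1R)-configured bicyclic ketol of step 2; the sense is assigned by analogy with amine-catalysed Michael additions of cyclic ketones, and the quinidine-derived pseudo-enantiomer of the catalyst would be used if it proved opposite.

**Route**

Step 1
Reactants: 1 pent-4-enal
Product: 2 2-methylidenepent-4-enal
Conditions: 37% aq. HCHO, pyrrolidine (10 mol %), EtCO2H (10 mol %), i-PrOH, 45 °C
Reagents that add atoms: formaldehyde, C=O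
Why: Amine-catalysed α-methylenation of an aldehyde (Mannich condensation, then elimination of the amine) is routine for unbranched aldehydes and leaves the remote terminal alkene untouched; no stereocenter is formed.

Step 2
Reactants: 2 2-methylidenepent-4-enal; 3 2-phenyl-1,3-dioxan-5-one
Product: 5 (1R,3S,5S,6S,7R)-6-hydroxy-3-phenyl-7-(prop-2-en-1-yl)-2,4-dioxabicyclo[3.3.1]nonan-9-one, via Michael adduct keto aldehyde 4 (not isolated)
Conditions: 9-amino(9-deoxy)epi-quinine (20 mol %), CF3CO2H (40 mol %), THF, rt, prolonged stirring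
Reagents that add atoms: none
Why: The primary amine and ketone 3 give an enamine whose α-carbon adds axially to the CH2 terminus of enal 2 (Michael addition, first C–C bond); the enamine re-formed at the other α-carbon of adduct 4 then attacks the tethered aldehyde (intramolecular aldol, second C–C bond) and hydrolysis returns the catalyst. The closest known reaction type is the Stork α,α′-annulation of cyclic-ketone enamines with acroleins to 2-substituted bicyclo[3.3.1]nonan-9-ones, used here in its catalytic enamine Michael/aldol form. The carbocycle closes by a 6-(enolendo)-exo-trig aldol, the dioxane ring being carried in from 3. C-1 is set by the catalyst, which selects one of the two enantiotopic α-carbons of 3 for attack on the axial face of the chair that keeps phenyl equatorial (this also makes C-3 stereogenic, phenyl exo); C-5 must be cis to C-1 because the three-carbon bridge can only span the dioxanone diaxially; C-7, epimerisable α to the aldehyde in 4, closes with allyl equatorial to avoid the 3,7-transannular contact; the C-6 hydroxyl should settle equatorial, trans to allyl, because the aldol is reversible under the amine/acid conditions. The step needs α,α′- instead of α,α-bond formation and 1,4- before 1,2-addition to the enal; the first is secured by the substituent that blocks a second enamine at the alkylated α-carbon, the second by the soft enamine donor and the unhindered CH2 acceptor terminus.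

Step 3
Reactants: 5 (1R,3S,5S,6S,7R)-6-hydroxy-3-phenyl-7-(prop-2-en-1-yl)-2,4-dioxabicyclo[3.3.1]nonan-9-one
Product: 6 (1R,3S,5S,6S,7R)-9-oxo-3-phenyl-7-(prop-2-en-1-yl)-2,4-dioxabicyclo[3.3.1]nonan-6-yl (2E)-2-methylbut-2-enoate
Conditions: (E)-2-methylbut-2-enoyl chloride, pyridine, DMAP (cat.), CH2Cl2, 0 °C to rt
Reagents that add atoms: tigloyl chloride ((2E)-2-methylbut-2-enoyl chloride), ClC(=O)/C(C)=C/C
Why: DMAP-catalysed O-acylation of the unhindered equatorial secondary alcohol occurs with retention; because both α-carbons of the ketone are bridgeheads the β-acyloxy ketone cannot enolise or eliminate (Bredt's rule), so the natural ester can serve as the protecting group from here on.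

Step 4
Reactants: 6 (1R,3S,5S,6S,7R)-9-oxo-3-phenyl-7-(prop-2-en-1-yl)-2,4-dioxabicyclo[3.3.1]nonan-6-yl (2E)-2-methylbut-2-enoate
Product: 7 (1R,3S,5S,6S,7R,9S)-9-hydroxy-9-methyl-3-phenyl-7-(prop-2-en-1-yl)-2,4-dioxabicyclo[3.3.1]nonan-6-yl (2E)-2-methylbut-2-enoate
Conditions: MeMgBr, CeCl3, THF, −78 °C
Reagents that add atoms: methylmagnesium bromide, C[Mg]Br
Why: Organocerium 1,2-addition is selective for the ketone over the conjugated ester, and the methyl group should enter from the dioxane face, which is the axial trajectory preferred by 1,3-dioxan-5-ones (ring oxygens in place of 1,3-diaxial hydrogens) and at the same time the equatorial trajectory on the cyclohexanone ring, so the new hydroxyl ends axial on the carbocycle and anti to both acetal C–O bonds.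

Step 5
Reactants: 7 (1R,3S,5S,6S,7R,9S)-9-hydroxy-9-methyl-3-phenyl-7-(prop-2-en-1-yl)-2,4-dioxabicyclo[3.3.1]nonan-6-yl (2E)-2-methylbut-2-enoate
Product: 8 (1S,2S,3S,4R,6R)-2,3,4-trihydroxy-3-methyl-6-(prop-2-en-1-yl)cyclohexyl (2E)-2-methylbut-2-enoate
Conditions: AcOH/H2O (4:1), 50 °C
Reagents that add atoms: none
Why: Acid-catalysed hydrolysis of the benzylidene acetal frees the 1,3-diaxial diol without touching the ester, the alkenes or any stereocenter.

Step 6
Reactants: 8 (1S,2S,3S,4R,6R)-2,3,4-trihydroxy-3-methyl-6-(prop-2-en-1-yl)cyclohexyl (2E)-2-methylbut-2-enoate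
Product: 10 (1R,2S,3S,4R,6S)-2-hydroxy-1-methyl-4-(prop-2-en-1-yl)-7-oxabicyclo[4.1.0]heptan-3-yl (2E)-2-methylbut-2-enoate, via monomesylate 9 (not isolated)
Conditions: MsCl (1.05 equiv), Et3N, CH2Cl2, −40 °C; then DBU, 0 °C to rt
Reagents that add atoms: none
Why: Sulfonylation should take the less hindered of the two axial secondary hydroxyls (C-4, next to the ring CH2, rather than C-2, wedged between the quaternary carbon and the ester-bearing carbon), after which the tertiary alkoxide, antiperiplanar to the mesylate, closes the epoxide by intramolecular SN2 displacement with inversion at C-4 (trans-diaxial halohydrin-type closure), placing the epoxide anti to the tiglate and syn to the allyl group.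

Step 7
Reactants: 10 (1R,2S,3S,4R,6S)-2-hydroxy-1-methyl-4-(prop-2-en-1-yl)-7-oxabicyclo[4.1.0]heptan-3-yl (2E)-2-methylbut-2-enoate
Product: 11 (1R,2S,3S,4S,6S)-2-hydroxy-1-methyl-4-(2-oxoethyl)-7-oxabicyclo[4.1.0]heptan-3-yl (2E)-2-methylbut-2-enoate
Conditions: OsO4 (2 mol %), NaIO4, 2,6-lutidine, 1,4-dioxane/H2O (3:1), rt
Reagents that add atoms: osmium tetroxide (catalytic oxygen carrier), O=[Os](=O)(=O)=O; sodium periodate (terminal oxidant), [Na+].[O-]I(=O)(=O)=O
Why: Lemieux–Johnson cleavage (catalytic dihydroxylation, then periodate glycol cleavage) should be selective for the monosubstituted terminal alkene over the electron-poor trisubstituted tiglate alkene, and the trans 1,3-relation of the free hydroxyl and the new aldehyde arm prevents lactol formation.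

Step 8
Reactants: 11 (1R,2S,3S,4S,6S)-2-hydroxy-1-methyl-4-(2-oxoethyl)-7-oxabicyclo[4.1.0]heptan-3-yl (2E)-2-methylbut-2-enoate
Product: 12 (1R,2S,3S,4S,6S)-2-hydroxy-1-methyl-4-(3-oxoprop-1-en-2-yl)-7-oxabicyclo[4.1.0]heptan-3-yl (2E)-2-methylbut-2-enoate
Conditions: CH2=NMe2+ I− (Eschenmoser's salt), Et3N, CH2Cl2, rt
Reagents that add atoms: N,N-dimethylmethyleneiminium iodide, C=[N+](C)C.[I-]
Why: Mannich reaction of the enolisable aldehyde with the iminium salt followed by base-induced loss of dimethylamine (α-methylenation) gives the α-substituted acrolein under conditions too mild to enolise toward the ring stereocenter or to open the epoxide.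

Step 9
Reactants: 13 2-methylbut-3-yn-2-ol
Product: 15 (3E)-4-iodo-2-methylbut-3-en-2-ol, via alkenylstannane 14 (not isolated)
Conditions: Bu3SnH, PdCl2(PPh3)2 (1 mol %), THF, 0 °C; then I2, CH2Cl2, 0 °C
Reagents that add atoms: iodine, II
Why: Palladium-catalysed syn-hydrostannation of the terminal alkyne places tin on the terminal carbon away from the tertiary carbinol, and iododestannylation with retention gives the E-alkenyl iodide.

Step 10
Reactants: 12 (1R,2S,3S,4S,6S)-2-hydroxy-1-methyl-4-(3-oxoprop-1-en-2-yl)-7-oxabicyclo[4.1.0]heptan-3-yl (2E)-2-methylbut-2-enoate; 15 (3E)-4-iodo-2-methylbut-3-en-2-ol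
Product: 16 (1R,2S,3S,4S,6S)-4-[(4E)-3,6-dihydroxy-6-methylhepta-1,4-dien-2-yl]-2-hydroxy-1-methyl-7-oxabicyclo[4.1.0]heptan-3-yl (2E)-2-methylbut-2-enoate (both configurations at the new side-chain carbinol)
Conditions: CrCl2 (5 equiv), NiCl2 (2 mol %), DMSO, rt
Reagents that add atoms: none
Why: Nozaki–Hiyama–Kishi coupling: the alkenylchromium species generated with nickel catalysis adds 1,2 to the aldehyde only, with retention of the E geometry and tolerance of the free hydroxyls, the ester and the isolated epoxide; the new carbinol carbon forms without control, which is irrelevant because it is oxidised next.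

Step 11
Reactants: 16 (1R,2S,3S,4S,6S)-4-[(4E)-3,6-dihydroxy-6-methylhepta-1,4-dien-2-yl]-2-hydroxy-1-methyl-7-oxabicyclo[4.1.0]heptan-3-yl (2E)-2-methylbut-2-enoate
Product: 17 (1S,3S,4S,6S)-4-[(4E)-6-hydroxy-6-methyl-3-oxohepta-1,4-dien-2-yl]-1-methyl-2-oxo-7-oxabicyclo[4.1.0]heptan-3-yl (2E)-2-methylbut-2-enoate (target, CNP0263368.1)
Conditions: Dess–Martin periodinane (3 equiv), NaHCO3, CH2Cl2, 0 °C to rt
Reagents that add atoms: none
Why: Dess–Martin oxidation converts both secondary carbinols (ring and bis-allylic) to ketones in one buffered, non-basic operation, which leaves the tertiary allylic alcohol, the epoxide and the now epimerisable acyloxy-bearing ring carbon (already in the favoured trans arrangement with the side chain) unchanged.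

**Compound list**

1 | pent-4-enal | C=CCCC=O | starting material
2 | 2-methylidenepent-4-enal | C=CCC(=C)C=O | intermediate
3 | 2-phenyl-1,3-dioxan-5-one | O=C1COC(c2ccccc2)OC1 | starting material
4 | 2-{[(2R,4R)-5-oxo-2-phenyl-1,3-dioxan-4-yl]methyl}pent-4-enal (aldehyde α-carbon not fixed) | C=CCC(C=O)C[C@H]1O[C@H](c2ccccc2)OCC1=O | intermediate
5 | (1R,3S,5S,6S,7R)-6-hydroxy-3-phenyl-7-(prop-2-en-1-yl)-2,4-dioxabicyclo[3.3.1]nonan-9-one | C=CC[C@@H]1C[C@H]2O[C@H](c3ccccc3)O[C@H](C2=O)[C@H]1O | intermediate
6 | (1R,3S,5S,6S,7R)-9-oxo-3-phenyl-7-(prop-2-en-1-yl)-2,4-dioxabicyclo[3.3.1]nonan-6-yl (2E)-2-methylbut-2-enoate | C=CC[C@@H]1C[C@H]2O[C@H](c3ccccc3)O[C@H](C2=O)[C@H]1OC(=O)/C(C)=C/C | intermediate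
7 | (1R,3S,5S,6S,7R,9S)-9-hydroxy-9-methyl-3-phenyl-7-(prop-2-en-1-yl)-2,4-dioxabicyclo[3.3.1]nonan-6-yl (2E)-2-methylbut-2-enoate | C=CC[C@@H]1C[C@H]2O[C@H](c3ccccc3)O[C@H]([C@@]2(C)O)[C@H]1OC(=O)/C(C)=C/C | intermediate
8 | (1S,2S,3S,4R,6R)-2,3,4-trihydroxy-3-methyl-6-(prop-2-en-1-yl)cyclohexyl (2E)-2-methylbut-2-enoate | C=CC[C@@H]1C[C@@H](O)[C@](C)(O)[C@@H](O)[C@H]1OC(=O)/C(C)=C/C | intermediate
9 | (1S,2S,3R,4R,6R)-2,3-dihydroxy-4-(methanesulfonyloxy)-3-methyl-6-(prop-2-en-1-yl)cyclohexyl (2E)-2-methylbut-2-enoate | C=CC[C@@H]1C[C@@H](OS(C)(=O)=O)[C@](C)(O)[C@@H](O)[C@H]1OC(=O)/C(C)=C/C | intermediate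
10 | (1R,2S,3S,4R,6S)-2-hydroxy-1-methyl-4-(prop-2-en-1-yl)-7-oxabicyclo[4.1.0]heptan-3-yl (2E)-2-methylbut-2-enoate | C=CC[C@@H]1C[C@@H]2O[C@]2(C)[C@@H](O)[C@H]1OC(=O)/C(C)=C/C | intermediate
11 | (1R,2S,3S,4S,6S)-2-hydroxy-1-methyl-4-(2-oxoethyl)-7-oxabicyclo[4.1.0]heptan-3-yl (2E)-2-methylbut-2-enoate | O=CC[C@@H]1C[C@@H]2O[C@]2(C)[C@@H](O)[C@H]1OC(=O)/C(C)=C/C | intermediate
12 | (1R,2S,3S,4S,6S)-2-hydroxy-1-methyl-4-(3-oxoprop-1-en-2-yl)-7-oxabicyclo[4.1.0]heptan-3-yl (2E)-2-methylbut-2-enoate | C=C(C=O)[C@@H]1C[C@@H]2O[C@]2(C)[C@@H](O)[C@H]1OC(=O)/C(C)=C/C | intermediate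
13 | 2-methylbut-3-yn-2-ol | C#CC(C)(C)O | starting material
14 | (3E)-2-methyl-4-(tributylstannyl)but-3-en-2-ol | CCCC[Sn](CCCC)(CCCC)/C=C/C(C)(C)O | intermediate
15 | (3E)-4-iodo-2-methylbut-3-en-2-ol | I/C=C/C(C)(C)O | intermediate
16 | (1R,2S,3S,4S,6S)-4-[(4E)-3,6-dihydroxy-6-methylhepta-1,4-dien-2-yl]-2-hydroxy-1-methyl-7-oxabicyclo[4.1.0]heptan-3-yl (2E)-2-methylbut-2-enoate (side-chain carbinol as epimer mixture) | C=C(C(O)/C=C/C(C)(C)O)[C@@H]1C[C@@H]2O[C@]2(C)[C@@H](O)[C@H]1OC(=O)/C(C)=C/C | intermediate
17 | (1S,3S,4S,6S)-4-[(4E)-6-hydroxy-6-methyl-3-oxohepta-1,4-dien-2-yl]-1-methyl-2-oxo-7-oxabicyclo[4.1.0]heptan-3-yl (2E)-2-methylbut-2-enoate | C=C(C(=O)/C=C/C(C)(C)O)[C@@H]1C[C@@H]2O[C@]2(C)C(=O)[C@H]1OC(=O)/C(C)=C/C | target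

**Step count and risks**

Total step count: 11. Longest linear sequence: 10 steps (steps 1 to 8, then 10 and 11; step 9 makes the side-chain fragment).

Steps most likely to fail:

Step 2. The process at risk is weak discrimination between the two enantiotopic α-carbons of the dioxanone in the Michael event, or a background reaction through an achiral enol, so that the ketol forms with low enantiomeric purity. The fallback replaces asymmetric catalysis by resolution. It sets out from 2 and 3, which are annulated with pyrrolidine and acetic acid (achiral Stork-type enamine conditions) to give 5 as a racemate, that is together with its antipode, the (1S,3R,5R,6R,7S)-ketol F1. Lipase-catalysed transesterification (Burkholderia cepacia lipase, vinyl acetate, tert-butyl methyl ether) should, by the empirical rule for cyclic secondary carbinols, acetylate the (6R)-carbinol of F1 to the acetate of the antipode F2 and leave 5. After chromatographic separation the route is rejoined at 5.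

Step 3. The process at risk is incomplete equilibration of the aldol in step 2, so that the carbinol reaches the acylation axial (cis to the allyl group); esterification with retention would then fix the wrong configuration at the ester-bearing carbon. The fallback uses inversion instead of retention. It sets out from 2 and 3 under kinetic aldol control (short reaction time, low temperature), where the hydrogen-bonded closed transition state should give the axial epimer, the (1R,3S,5S,6R,7R)-ketol F3. Mitsunobu esterification of F3 with tiglic acid (PPh3, DIAD, toluene) displaces the activated axial hydroxyl from the equatorial side with inversion and gives 6, where the route is rejoined.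

Step 6. The processes at risk are sulfonylation at the wrong secondary hydroxyl, base-induced migration of the epoxide to the neighbouring carbinol (Payne-type equilibration), and migration of the tigloyl group to the adjacent axial hydroxyl. The fallback differentiates the hydroxyls by protection instead of by selective sulfonylation. It sets out from 5: methyl addition (MeMgBr, CeCl3, THF, −78 °C) gives the diol acetal F4, and aqueous acetic acid gives the tetraol F5. 2,2-Dimethoxypropane with PPTS then ties the cis-vicinal diol as the acetonide F6; the diaxial 1,3-diol would need a strained bridged acetonide with an inside methyl group and should not compete. The only free secondary hydroxyl is mesylated (MsCl, Et3N) to the mesylate acetonide F7, aqueous acid removes the acetonide to give the mesyl triol F8, and tigloyl chloride with pyridine at low temperature acylates the equatorial hydroxyl in preference to the hindered axial one. This gives 9, where the route is rejoined before the DBU treatment of step 6.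

**Further compounds**

F1 | step 2 | (1S,3R,5R,6R,7S)-6-hydroxy-3-phenyl-7-(prop-2-en-1-yl)-2,4-dioxabicyclo[3.3.1]nonan-9-one (antipode of 5) | C=CC[C@H]1C[C@@H]2O[C@@H](c3ccccc3)O[C@@H](C2=O)[C@@H]1O
F2 | step 2 | (1S,3R,5R,6R,7S)-9-oxo-3-phenyl-7-(prop-2-en-1-yl)-2,4-dioxabicyclo[3.3.1]nonan-6-yl acetate | C=CC[C@H]1C[C@@H]2O[C@@H](c3ccccc3)O[C@@H](C2=O)[C@@H]1OC(C)=O
F3 | step 3 | (1R,3S,5S,6R,7R)-6-hydroxy-3-phenyl-7-(prop-2-en-1-yl)-2,4-dioxabicyclo[3.3.1]nonan-9-one (axial carbinol epimer of 5) | C=CC[C@@H]1C[C@H]2O[C@H](c3ccccc3)O[C@H](C2=O)[C@@H]1O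
F4 | step 6 | (1R,3S,5S,6S,7R,9S)-9-methyl-3-phenyl-7-(prop-2-en-1-yl)-2,4-dioxabicyclo[3.3.1]nonane-6,9-diol | C=CC[C@@H]1C[C@H]2O[C@H](c3ccccc3)O[C@H]([C@@]2(C)O)[C@H]1O
F5 | step 6 | (1R,2S,3S,4S,5R)-2-methyl-5-(prop-2-en-1-yl)cyclohexane-1,2,3,4-tetrol | C=CC[C@@H]1C[C@@H](O)[C@](C)(O)[C@@H](O)[C@H]1O
F6 | step 6 | 3,4-O-isopropylidene acetal of tetraol F5 (cis-fused dioxolane on the two carbinols next to the allyl-bearing carbon) | C=CC[C@@H]1C[C@@H](O)[C@](C)(O)[C@H]2OC(C)(C)O[C@@H]12
F7 | step 6 | methanesulfonate of F6 at its free secondary hydroxyl | C=CC[C@@H]1C[C@@H](OS(C)(=O)=O)[C@](C)(O)[C@H]2OC(C)(C)O[C@@H]12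
F8 | step 6 | 1-O-methanesulfonate of tetraol F5 (mesyl triol) | C=CC[C@@H]1C[C@@H](OS(C)(=O)=O)[C@](C)(O)[C@@H](O)[C@H]1O
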